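**Retrosynthetic overview**
- Feature: both hydroxyl oxygens sit ortho to the carbons that hold the bridging ether oxygen. These are O on C1 of ring A (the 2,4-dibromo ring, bridge at C6) and O on C1' of ring B (the 3,6-dibromo ring, bridge at C2'). Each OH is traced back to a formyl group on the same carbon.
- Last disconnections: the C1–O and C1'–O bonds. They go back through the bis-formate to the C1–CHO and C1'–CHO bonds of a bis-aldehyde diaryl ether (twofold Baeyer–Villiger/Dakin-type oxygen insertion, then methanolysis).
- Before that: the O–C6 bond of ring A. It is made by SNAr of the ring B salicylaldehyde phenolate on 2,4-dibromo-6-fluorobenzaldehyde, whose formyl group activates the fluoride.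
- The ring B aldehyde comes from ortho-formylation of 2,5-dibromophenol at its only free ortho carbon.
- No ring is formed. Both benzene rings are bought with all four bromines in place, so no bromination regiochemistry has to be solved.

Key step: step 3

Remark: the target has no stereocentre and its ether axis should rotate freely, so no stereocontrol is needed; compounds 1 and 4 are taken to be catalogue chemicals.

Step 1
Reactants: 1 2,5-dibromophenol
Product: 3 3,6-dibromo-2-hydroxybenzaldehyde, via 3,6-dibromo-2-(hydroxymethyl)phenol 2 (not isolated)
Conditions: MgCl2 (anhydrous), Et3N, (CH2O)n, MeCN, reflux; then 1 M HCl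
Reagents that add atoms: paraformaldehyde, reacting as formaldehyde, C=O
Why: In this Casnati–Skattebøl ortho-formylation, magnesium holds the phenolate oxygen of 1 and formaldehyde together so that the C–C bond can form only at the single free ortho carbon C6 (C2 carries Br), and the resulting benzylic alcohol 2 is oxidised to 3 by Oppenauer-type hydride transfer to a second formaldehyde.

Step 2
Reactants: 3 3,6-dibromo-2-hydroxybenzaldehyde; 4 2,4-dibromo-6-fluorobenzaldehyde (slight excess)
Product: 5 2,4-dibromo-6-(3,6-dibromo-2-formylphenoxy)benzaldehyde
Conditions: Cs2CO3, 4 Å MS, DMAc, 100 °C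
Reagents that add atoms: none
Why: In this SNAr (addition–elimination) the phenolate of 3 adds to C6 of 4, where the ortho formyl group and the two meta bromines stabilise the Meisenheimer anion, and fluoride should leave far faster than either bromide, so no transition-metal catalyst that could insert into the four C–Br bonds is needed.

Step 3
Reactants: 5 2,4-dibromo-6-(3,6-dibromo-2-formylphenoxy)benzaldehyde
Product: 8 2,4-dibromo-6-(3,6-dibromo-2-formyloxyphenoxy)phenyl formate, via ring-A monoformate 6 (not isolated), via ring-B monoformate 7 (not isolated)
Conditions: urea·H2O2 (excess), (CF3CO)2O, Na2HPO4, CH2Cl2, 0 °C to rt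
Reagents that add atoms: urea–hydrogen peroxide, NC(N)=O.OO (its peroxide oxygen is delivered through trifluoroperacetic acid, OOC(=O)C(F)(F)F, made in the flask)
Why: Trifluoroperacetic acid adds to each formyl carbon to give a peroxy-hemiacetal (Criegee adduct), in which the aryl carbon (C1 of ring A, C1' of ring B) shifts to the near peroxide oxygen as trifluoroacetate leaves, so the C1–O and C1'–O bonds form as formate esters; the two insertions are independent and run through monoformate 6 or 7 to the same bis-formate 8. The closest known reaction type is the Baeyer–Villiger (Dakin-type) oxidation of ortho-alkoxy- and ortho-aryloxybenzaldehydes to aryl formates, applied here twice in one molecule. No ring is closed and no stereocentre is created. The selectivity needed is aryl over hydride migration in each adduct, and three things secure it: the lone pair of the bridging oxygen, which is ortho to both migrating carbons and stabilises the positive charge building up there; the two ortho neighbours (Br and OAr) of each formyl group, whose strain is released on migration; and the very good leaving group of this peracid, which offsets the retarding effect of the bromines. The tetrabrominated rings are too electron-poor for electrophilic hydroxylation, the C–Br bonds and the ether are inert to peracid, and the anhydrous peroxide source with Na2HPO4 as acid scavenger should keep the formates intact so that no free phenol meets the oxidant.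

Step 4
Reactants: 8 2,4-dibromo-6-(3,6-dibromo-2-formyloxyphenoxy)phenyl formate (crude)
Product: 11 2,4-dibromo-6-(3,6-dibromo-2-hydroxyphenoxy)phenol, via residual ring-B formate 9 (not isolated), via residual ring-A formate 10 (not isolated)
Conditions: K2CO3, MeOH, 0 °C to rt, short contact; then 1 M HCl
Reagents that add atoms: none
Why: This is a base-mediated transesterification (methanolysis) of aryl formates, which are very labile because the brominated phenolates are good leaving groups, and the low temperature should keep those phenolates from Smiles-type aryl migration or displacement of an ortho bromide before acidification gives the bis-phenol 11.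

**Compound list**
1 | 2,5-dibromophenol | Oc1cc(Br)ccc1Br | starting material
2 | 3,6-dibromo-2-(hydroxymethyl)phenol (held as its magnesium salt, not isolated) | OCc1c(Br)ccc(Br)c1O | intermediate
3 | 3,6-dibromo-2-hydroxybenzaldehyde | O=Cc1c(Br)ccc(Br)c1O | intermediate
4 | 2,4-dibromo-6-fluorobenzaldehyde | O=Cc1c(F)cc(Br)cc1Br | starting material
5 | 2,4-dibromo-6-(3,6-dibromo-2-formylphenoxy)benzaldehyde | O=Cc1c(Br)cc(Br)cc1Oc1c(Br)ccc(Br)c1C=O | intermediate
6 | 2,4-dibromo-6-(3,6-dibromo-2-formylphenoxy)phenyl formate (ring-A monoformate, not isolated) | O=COc1c(Br)cc(Br)cc1Oc1c(Br)ccc(Br)c1C=O | intermediate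
7 | 3,6-dibromo-2-(3,5-dibromo-2-formylphenoxy)phenyl formate (ring-B monoformate, not isolated) | O=Cc1c(Br)cc(Br)cc1Oc1c(Br)ccc(Br)c1OC=O | intermediate
8 | 2,4-dibromo-6-(3,6-dibromo-2-formyloxyphenoxy)phenyl formate | O=COc1c(Br)cc(Br)cc1Oc1c(Br)ccc(Br)c1OC=O | intermediate
9 | 3,6-dibromo-2-(3,5-dibromo-2-hydroxyphenoxy)phenyl formate (not isolated) | Oc1c(Br)cc(Br)cc1Oc1c(Br)ccc(Br)c1OC=O | intermediate
10 | 2,4-dibromo-6-(3,6-dibromo-2-hydroxyphenoxy)phenyl formate (not isolated) | O=COc1c(Br)cc(Br)cc1Oc1c(Br)ccc(Br)c1O | intermediate
11 | 2,4-dibromo-6-(3,6-dibromo-2-hydroxyphenoxy)phenol | Oc1c(Br)cc(Br)cc1Oc1c(Br)ccc(Br)c1O | target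

Total step count: 4. Longest linear sequence: 4 (1 → 3 → 5 → 8 → 11).

**Steps most likely to fail**

1. Step 3.
   - Risk: each ring is drained by two bromines, so the hydride shift in the Criegee adduct may overtake the aryl shift. Carbon would then be oxidised instead of oxygen being inserted. The second insertion may also lag behind the first, and early loss of a formate would expose a phenol to the peracid.
   - Fallback: it sets out from 5 and comes back at 11. MeMgBr (THF, −78 °C) adds to both formyl groups to give the bis(1-hydroxyethyl) diaryl ether F1, a diastereomer mixture of no consequence. Dess–Martin periodinane (CH2Cl2, rt) turns it into the bis(aryl methyl ketone) F2.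
   - In the Criegee adducts of F2 the only competitor of aryl is methyl, the poorest migrating group. Trifluoroperacetic acid under the conditions of step 3 should therefore give the more robust bis-acetate F3. K2CO3 in MeOH followed by acid then leads to 11.

2. Step 2.
   - Risk: the phenolate of 3 is weakly basic and flanked on both sides (Br and CHO), so addition to 4 may be slow. Under forcing conditions, traces of water may hydrolyse the fluoride, the preference for fluoride over bromide may erode, and aryloxy groups may exchange between product and phenolate.
   - Fallback: it forms the other C–O bond of the ether (O–C2' of ring B) with the roles of the rings exchanged. It sets out from 4 and comes back at 5. NaOMe in MeOH (reflux) replaces the fluoride to give 2,4-dibromo-6-methoxybenzaldehyde F4. BCl3 (CH2Cl2, −78 °C to rt) removes the methyl group next to the carbonyl by chelation to give 2,4-dibromo-6-hydroxybenzaldehyde F5.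
   - The phenolate of F5 has only one ortho neighbour. With Cs2CO3 in DMAc it should displace the fluoride of purchased 3,6-dibromo-2-fluorobenzaldehyde F6, which is activated by an ortho formyl group and an ortho bromine, to give 5.

3. Step 1.
   - Risk: C–C bond formation at a crowded ortho carbon of an electron-poor phenol may stall. Prolonged heating may then lead to O-alkylation of the phenol by formaldehyde-derived species.
   - Fallback: it replaces electrophilic formylation with directed ortho-metalation. It sets out from 1 and comes back at 3. MOMCl and iPr2NEt (CH2Cl2) give 1,4-dibromo-2-(methoxymethoxy)benzene F7. LiN(iPr)2 (THF, −78 °C) removes the most acidic proton, the one between OMOM and Br, to give 3,6-dibromo-2-(methoxymethoxy)phenyllithium F8.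
   - F8 is quenched cold with DMF, before any halogen migration can set in, to give 3,6-dibromo-2-(methoxymethoxy)benzaldehyde F9. HCl in MeOH (50 °C) then releases 3.

**Further compounds**
F1 | step 3 | 1-{2,4-dibromo-6-[3,6-dibromo-2-(1-hydroxyethyl)phenoxy]phenyl}ethanol (mixture of diastereomers, both carbinol centres erased in the next operation) | CC(O)c1c(Br)cc(Br)cc1Oc1c(Br)ccc(Br)c1C(C)O
F2 | step 3 | 1-[2-(2-acetyl-3,6-dibromophenoxy)-4,6-dibromophenyl]ethanone | CC(=O)c1c(Br)cc(Br)cc1Oc1c(Br)ccc(Br)c1C(C)=O
F3 | step 3 | 2-(2-acetoxy-3,6-dibromophenoxy)-4,6-dibromophenyl acetate | CC(=O)Oc1c(Br)cc(Br)cc1Oc1c(Br)ccc(Br)c1OC(C)=O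
F4 | step 2 | 2,4-dibromo-6-methoxybenzaldehyde | COc1cc(Br)cc(Br)c1C=O
F5 | step 2 | 2,4-dibromo-6-hydroxybenzaldehyde | Oc1cc(Br)cc(Br)c1C=O
F6 | step 2 | 3,6-dibromo-2-fluorobenzaldehyde (purchased) | O=Cc1c(F)c(Br)ccc1Br
F7 | step 1 | 1,4-dibromo-2-(methoxymethoxy)benzene | COCOc1cc(Br)ccc1Br
F8 | step 1 | 3,6-dibromo-2-(methoxymethoxy)phenyllithium | [Li]c1c(Br)ccc(Br)c1OCOC
F9 | step 1 | 3,6-dibromo-2-(methoxymethoxy)benzaldehyde | COCOc1c(Br)ccc(Br)c1C=O
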